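## The problem

Glycyrrhizaisoflavone C (25) is a 7-hydroxyisoflavone (rings A and C) with a pentasubstituted ring B. C1' is bonded to chromone C3, C2' carries a methoxy group, and C3'/C4' are fused to a 2,2-dimethyldihydropyran (ring D) whose oxygen sits on C4'. C6' carries a free hydroxyl and C5' holds the only ring-B hydrogen. The molecule has no stereocentre, so the whole difficulty is regiochemical. Ring B carries three oxygens in a 1,3,5 relationship that must end as three different functions: a methyl ether, a cyclic tertiary alkyl ether and a free phenol. The C3–C1' bond is flanked by oxygen on both ortho carbons, which crowds ring C closure and every late reaction near that axis. The C6' oxygen is meta to both the C2' and the C4' oxygen, so electrophilic substitution or phenol oxidation on a 2',4'-dioxygenated ring goes to C5' and cannot deliver it. The chromone is opened at C2 by hot alkali and its C2–C3 double bond can be over-reduced, free phenols on the electron-rich ring B do not tolerate oxidants, and the aryl methyl ether must survive the final deprotection. The enabling feature is that chromone C2 and ring-B C6' are 1,4-related through C3 and C1'. An oxygen on a one-carbon substituent at C2 therefore reaches C6' through a six-membered ring. With the methoxy group on C2', C6'–H is the only ortho C–H of ring B. A carboxyl on C2 is what an oxalyl closure of ring C leaves behind, and isoflavone-2-carboxylic acids lose it again by decarboxylation.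

## Retrosynthesis

**25 to 24.** The two phenolic O–H bonds are traced back to benzyl ethers in 24. Benzyl is preferred to methyl or acetal groups because it survives alkali, the oxidative key step and heating, and it is removed by hydrogenolysis, which leaves the C2' methyl ether and the ring D ether alone. Using the same group on both phenols keeps the unmasking to one step.

**24 to 23.** The C2–H bond of the chromone is traced back to a C2–carboxyl bond in acid 23. Isoflavone-2-carboxylic acids are known to decarboxylate, so the extra carbon costs one step to remove. The forward reaction must be a protodecarboxylation mild enough for two benzyl ethers.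

**23 to 20.** The carboxyl of 23 and its C6' benzyloxy group are joined back into the aryl ester of pentacyclic lactone 20. The free hydroxy acid would re-close on acidification, so the forward sequence must open the lactone with base and cap the phenoxide with benzyl bromide (14) before any acid is added. Benzyl ester 22 forms alongside and is saponified in the same flask.

**20 to 19 (key disconnection).** The C6'–O bond of the lactone is cut, giving acid 19. Neighbouring cuts were weighed against it. Direct electrophilic hydroxylation would attack C5'. Carrying the oxygen from the start means differentiating three phloroglucinol oxygens. This cut instead removes one oxygen from ring B altogether, so every earlier intermediate has a dioxygenated ring B with a single ortho substituent on the aryl–chromone axis. The forward reaction is a carboxylate-directed palladium C–H lactonisation, which needs only that C6'–H be the one C–H the carboxylate can reach.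

**19 to 18 to 15 + 16.** Ring C is opened at O1–C2 and C2–C3, leading through ester 18 to deoxybenzoin 15 and ethyl chlorooxoacetate (16). A one-carbon closure would give the plain isoflavone with no handle at C2. The two-carbon oxalyl unit installs C2 and the directing carboxyl in one operation. The forward steps are O-acylation with cyclodehydration in pyridine and a mild ester hydrolysis.

**15 to 13 to 11 + 12.** The benzyl ether of 15 comes from the 4-hydroxyl of deoxybenzoin 13 and benzyl bromide (14). The aryl–carbonyl bond of 13 is cut to resorcinol (12) and arylacetic acid 11. A cross-coupling of a 3-halochromone with a ring-B organometallic was set aside because it needs ring B halogenated at a position electrophiles do not choose and brings no C2 carboxyl. The forward reactions are a Friedel–Crafts acylation and a benzylation that discriminates the free 4-hydroxyl from the chelated 2-hydroxyl.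

**11 to 10 to 8.** Acid 11 comes from methyl ester 10, and the aromatic ring B of 10 is traced to cyclohexenone 8. The ketone carbon becomes the methoxy-bearing C2' (with methanol, 9), and the vinylogous ester oxygen becomes the ring D oxygen on C4'. Attaching the acetic acid chain to a pre-formed aromatic chroman would have to choose between two activated positions. Building ring B from a cyclohexenone fixes the chain position before the ring is aromatic.

**8 to 5 + 6.** The C–C bond between the ring and the acetate chain is cut, giving vinylogous ester 5 and methyl bromoacetate (6). Kinetic deprotonation of 5 occurs only at the ketone α' carbon, which becomes C1' of ring B, so regiochemistry is set by the enolate.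

**5 to 4 to 1 + 2.** Saturation of the pyran double bond leads back to 2H-pyran 4. Cutting its C4–C4a and O1–C2 bonds gives cyclohexane-1,3-dione (1) and 3-methylbut-2-enal (2). Ring D with its gem-dimethyl group and the oxygenated six-carbon precursor of ring B thus arise from two commodity chemicals in one condensation.

## Roads not taken

**Alternative 1:** ring B built by a pyrone-to-phloroglucinol isomerisation.
- **Cut:** C5'–C6' of ring B.
- **Key step:** methoxide in methanol opens the tetrasubstituted pyrone A1 at its lactone carbonyl. The enolate of the released methyl ketone then attacks the new ester and closes ring B as the resorcinol monomethyl ether A2.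
- **Merits:** all three ring-B oxygens arrive already differentiated, with the prenyl group between the methoxy and one hydroxyl, so ring D can close in one direction only. No C–H oxidation, no noble metal and no sacrificial carbon are needed. In these respects it is better than the chosen plan.
- **Weak points:** A1 needs carbon substituents on both C3 and C5 of a 4-methoxy-6-methylpyrone, and C5 of that nucleus is hard to alkylate. The ring closure needs the terminal methyl enolate, whereas the doubly activated γ-position is the thermodynamic site. The ester it must attack is a deactivated β-methoxyacrylate, and re-lactonisation competes. A2 then has a free hydroxyl next to the acetate chain, which lactonises readily, and the ring C closure would run on a ring B with two ortho oxygens.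
- **Comparison:** the chosen plan pays with one demanding catalytic step and three steps to remove the tether. Against that, acid 11 is reached by five classical steps and ring C is closed on a ring B with one ortho substituent.

**Alternative 2:** ring B assembled by a cyclobutenone–siloxyalkyne benzannulation.
- **Cut:** C1'–C2', C2'–C3' and C4'–C5'.
- **Key step:** heating the chromonyl cyclobutenone A3 with the siloxyalkyne A4 (Danheiser benzannulation). Four-electron ring opening gives a vinylketene, which adds the alkyne; a second ring opening and a six-electron closure give the isoflavone A5.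
- **Merits:** A5 carries a free C2' phenol, a silyl ether on C4' and a benzyl ether on C6'. The annulation is regiospecific and convergent, and the three oxygens can be addressed one by one. In convergence and in the certainty of the oxygen pattern it is better than the chosen plan.
- **Weak points:** both partners are bespoke. A3 joins a strained vinylogous ester to a chromone that is itself a Michael acceptor. A4 requires ynolate chemistry. The free C2' phenol of A5 must be methylated before any acid is used, or it will add to the isobutenyl side chain in the wrong direction. Ring D must be closed before hydrogenolysis, or the alkene is reduced.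
- **Comparison:** the chosen plan offers commodity starting materials and classical steps up to the key reaction, and ring D is in place from step 1. Its price is the late C–H lactonisation on an untested substrate type.

**Alternative 3:** propargyl ether Claisen cascade on a symmetric ring B.
- **Cut:** C3'–C4 of ring D (with re-formation of the O–C2 bond of ring D).
- **Key step:** heating the 1,1-dimethylpropargyl ether A6 gives a [3,3] shift, a 1,5-hydrogen shift and an oxa-six-electron electrocyclisation, leading to the dimethylchromene A7.
- **Merits:** this cascade is among the most dependable chromene syntheses. The two ortho positions of A6 are equivalent, so it has no regiochemical issue, and the chromene double bond would be reduced for free in the final hydrogenolysis. Its key step is clearly safer than the key step of the chosen plan.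
- **Weak points:** in A7 the two acetal-protected oxygens flanking C1' are no longer equivalent, but they are chemically very similar. The one next to ring D must become the methyl ether and the other the free phenol. After deprotection the hydroxyl that needs methylation is the more hindered one, so a protect–methylate–deprotect detour with uncertain selectivity is needed. A6 also requires ring C closure on a ring B with two ortho oxygens.
- **Comparison:** the chosen plan has no differentiation problem. The methyl ether is fixed when ring B is aromatised (8 to 10) and the hydroxyl is placed by the directed C–H reaction (19 to 20).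

Key step: step 10

## Route

Remark: the target has no stereocentre and the aryl–chromone axis is taken to rotate freely in all intermediates. The one stereocentre formed on the way (C6 of 8) is made as the racemate and is erased in step 4.

Step 1
Reactants: 1 cyclohexane-1,3-dione; 2 3-methylbut-2-enal
Product: 4 2,2-dimethyl-2,6,7,8-tetrahydro-5H-chromen-5-one, via 1-oxatriene 3 (not isolated)
Conditions: ethylenediammonium diacetate (10 mol%), MeOH, rt to 50 °C
Reagents that add atoms: 3-methylbut-2-enal (2), CC(C)=CC=O
Why: Knoevenagel condensation gives oxatriene 3, which closes by oxa-six-electron electrocyclisation (formal [3+3] annulation); this is standard for cyclic 1,3-diones and enals.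

Step 2
Reactants: 4 2,2-dimethyl-2,6,7,8-tetrahydro-5H-chromen-5-one
Product: 5 2,2-dimethyl-2,3,4,6,7,8-hexahydro-5H-chromen-5-one
Conditions: H2 (1 atm), 10% Pd/C, EtOAc, rt
Reagents that add atoms: none
Why: Catalytic hydrogenation should saturate the disubstituted pyran alkene, while the tetrasubstituted push–pull double bond of the vinylogous ester is inert under these conditions.

Step 3
Reactants: 5 2,2-dimethyl-2,3,4,6,7,8-hexahydro-5H-chromen-5-one; 6 methyl bromoacetate
Product: 8 methyl 2-(2,2-dimethyl-5-oxo-3,4,5,6,7,8-hexahydro-2H-chromen-6-yl)acetate (racemic), via lithium dienolate 7 (not isolated)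
Conditions: LiN(i-Pr)2, THF, −78 °C; then 6, DMPU, −78 to 0 °C
Reagents that add atoms: methyl bromoacetate (6), COC(=O)CBr
Why: Kinetic deprotonation of a vinylogous ester occurs at the α' carbon (Stork–Danheiser regiochemistry) and the enolate is alkylated by the reactive α-bromoester; the new stereocentre at C6 is formed racemic and is removed by aromatisation.

Step 4
Reactants: 8 methyl 2-(2,2-dimethyl-5-oxo-3,4,5,6,7,8-hexahydro-2H-chromen-6-yl)acetate; 9 methanol
Product: 10 methyl 2-(5-methoxy-2,2-dimethylchroman-6-yl)acetate
Conditions: I2 (2 equiv), MeOH, reflux
Reagents that add atoms: methanol (9), CO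
Why: Iodine–methanol oxidative aromatisation of a cyclohexenone: ketalisation and enol ether formation, α-iodination and loss of HI supply the missing unsaturation. The ketone carbon becomes the methoxy-bearing aromatic carbon and the vinylogous ester oxygen stays as the chroman oxygen.

Step 5
Reactants: 10 methyl 2-(5-methoxy-2,2-dimethylchroman-6-yl)acetate
Product: 11 2-(5-methoxy-2,2-dimethylchroman-6-yl)acetic acid
Conditions: LiOH·H2O, THF/MeOH/H2O, rt; then 1 M HCl
Reagents that add atoms: lithium hydroxide, [Li+].[OH-]
Why: Ordinary saponification of an unhindered methyl ester; the aryl ethers are inert to aqueous base.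

Step 6
Reactants: 11 2-(5-methoxy-2,2-dimethylchroman-6-yl)acetic acid; 12 resorcinol
Product: 13 1-(2,4-dihydroxyphenyl)-2-(5-methoxy-2,2-dimethylchroman-6-yl)ethan-1-one
Conditions: BF3·OEt2 (neat), 85 °C; then aq. NaOAc
Reagents that add atoms: resorcinol (12), Oc1cccc(O)c1
Why: Friedel–Crafts acylation of resorcinol at C4 by an arylacetic acid in BF3·OEt2 is the standard deoxybenzoin synthesis. Resorcinol, used in excess, is more nucleophilic than the chroman ring, and the product is protected from further acylation as its boron chelate.

Step 7
Reactants: 13 1-(2,4-dihydroxyphenyl)-2-(5-methoxy-2,2-dimethylchroman-6-yl)ethan-1-one; 14 benzyl bromide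
Product: 15 1-[4-(benzyloxy)-2-hydroxyphenyl]-2-(5-methoxy-2,2-dimethylchroman-6-yl)ethan-1-one
Conditions: 14 (1.05 equiv), K2CO3, acetone, reflux
Reagents that add atoms: benzyl bromide (14), BrCc1ccccc1
Why: Williamson etherification; the 2-hydroxyl is hydrogen-bonded to the ketone and much less nucleophilic, so 2,4-dihydroxyaryl ketones are benzylated selectively at the 4-oxygen.

Step 8
Reactants: 15 1-[4-(benzyloxy)-2-hydroxyphenyl]-2-(5-methoxy-2,2-dimethylchroman-6-yl)ethan-1-one; 16 ethyl chlorooxoacetate
Product: 18 ethyl 7-(benzyloxy)-3-(5-methoxy-2,2-dimethylchroman-6-yl)-4-oxo-4H-chromene-2-carboxylate, via O-ethoxalyl ester 17 (not isolated)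
Conditions: 16 (3 equiv), pyridine, 0 °C to rt, then 60 °C
Reagents that add atoms: ethyl chlorooxoacetate (16), CCOC(=O)C(=O)Cl
Why: Classical ethoxalyl chloride synthesis of isoflavone-2-carboxylates: O-acylation to 17, intramolecular addition of the ketone-activated benzylic carbon to the aryl ester carbonyl, and dehydration of the cyclic hemiketal. The benzylic carbon carries an aryl group with only one ortho substituent, so the closure is not unusually hindered.

Step 9
Reactants: 18 ethyl 7-(benzyloxy)-3-(5-methoxy-2,2-dimethylchroman-6-yl)-4-oxo-4H-chromene-2-carboxylate
Product: 19 7-(benzyloxy)-3-(5-methoxy-2,2-dimethylchroman-6-yl)-4-oxo-4H-chromene-2-carboxylic acid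
Conditions: LiOH·H2O (1.5 equiv), THF/H2O, 0 °C to rt; then 1 M HCl
Reagents that add atoms: lithium hydroxide, [Li+].[OH-]
Why: Chromone-2-carboxylates are activated esters that saponify under mild conditions, well below those needed for hydroxide to open ring C.

Step 10
Reactants: 19 7-(benzyloxy)-3-(5-methoxy-2,2-dimethylchroman-6-yl)-4-oxo-4H-chromene-2-carboxylic acid
Product: 20 pentacyclic lactone: compound 19 in which one carboxyl oxygen is bonded to chroman C7 (ring B C6'), giving a six-membered aryl ester ring fused to the chromone across C2–C3 and to ring B across C1'–C6'
Conditions: Pd(OAc)2 (10 mol%), N-acetylglycine (30 mol%), PhI(OAc)2 (2 equiv), KOAc (2 equiv), t-BuOH, 80 °C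
Reagents that add atoms: none
Why: The potassium carboxylate of 19 binds Pd(OAc)2, rotation about the C3–C1' axis brings C6'–H to the metal, and concerted metalation–deprotonation (N-acetylglycine as internal base) gives a seven-membered palladacycle. PhI(OAc)2 oxidises it to tetravalent palladium, and C(sp2)–O reductive elimination forms the C6'–O bond and returns divalent palladium. The closest known reaction is the carboxylate-directed C–H lactonisation of biaryl-2-carboxylic acids to benzo[c]chromen-6-ones with the same catalyst and oxidant; here the carboxyl sits on chromone C2, which keeps the same 1,4 relationship to the C–H bond. The one new ring, the six-membered lactone (O, carbonyl C, C2, C3, C1', C6'), closes by contraction of the palladacycle at an aromatic carbon and not by nucleophilic attack, so no Baldwin constraint applies. No stereocentre is created. Site selectivity: C2' is blocked by the methoxy group and a metalation mechanism cannot attack it ipso; C5'–H is out of reach of a C2-bound metal; ring A C5–H would need ketone direction, which the anionic carboxylate should outcompete in buffered tert-butanol, and any assistance from the C4 carbonyl toward ring B would reach the same C6'–H. Chemoselectivity: every phenol is capped (benzyl, methyl or chroman ether), so the trivalent iodine oxidant meets no free phenol.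

Step 11
Reactants: 20 pentacyclic lactone; 14 benzyl bromide
Product: 23 7-(benzyloxy)-3-[7-(benzyloxy)-5-methoxy-2,2-dimethylchroman-6-yl]-4-oxo-4H-chromene-2-carboxylic acid, via dipotassium salt 21 (not isolated), via benzyl ester 22 (not isolated)
Conditions: KOH (2.2 equiv), THF/H2O, rt; evaporate; 14 (2.5 equiv), DMF, 50 °C; then aq. KOH, rt; then 1 M HCl
Reagents that add atoms: potassium hydroxide, [K+].[OH-]; benzyl bromide (14), BrCc1ccccc1
Why: Hydroxide cleaves the aryl ester quickly because a phenoxide leaves; the phenoxide of 21 is benzylated before any acid is added, so the lactone cannot re-form. Whatever fraction of the carboxylate is benzylated to 22 converges on 23 when the activated benzyl ester is saponified in the same flask; this mirrors the classical base–alkylating agent ring opening of coumarins and benzocoumarins.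

Step 12
Reactants: 23 7-(benzyloxy)-3-[7-(benzyloxy)-5-methoxy-2,2-dimethylchroman-6-yl]-4-oxo-4H-chromene-2-carboxylic acid
Product: 24 7-(benzyloxy)-3-[7-(benzyloxy)-5-methoxy-2,2-dimethylchroman-6-yl]-4H-chromen-4-one
Conditions: Ag2CO3 (10 mol%), AcOH (5 mol%), DMSO, 120 °C
Reagents that add atoms: none
Why: Silver-catalysed protodecarboxylation: the silver carboxylate loses carbon dioxide to a C2–silver species stabilised by the adjacent ring oxygen, and acetic acid protonates it. Acids with an α-heteroatom are the best substrates, and isoflavone-2-carboxylic acids are known to decarboxylate even thermally.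

Step 13
Reactants: 24 7-(benzyloxy)-3-[7-(benzyloxy)-5-methoxy-2,2-dimethylchroman-6-yl]-4H-chromen-4-one
Product: 25 glycyrrhizaisoflavone C, 7-hydroxy-3-(7-hydroxy-5-methoxy-2,2-dimethylchroman-6-yl)-4H-chromen-4-one
Conditions: H2 (1 atm), 10% Pd/C, EtOAc/MeOH, rt, stopped at full conversion
Reagents that add atoms: none
Why: Hydrogenolysis should cleave both benzyl ethers; the aryl methyl ether, the chroman ether and, at atmospheric pressure with a short reaction time, the chromone double bond are retained.

## Compound list

1 | cyclohexane-1,3-dione | O=C1CCCC(=O)C1 | starting material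
2 | 3-methylbut-2-enal | CC(C)=CC=O | starting material
3 | 2-(3-methylbut-2-en-1-ylidene)cyclohexane-1,3-dione (1-oxatriene) | CC(C)=CC=C1C(=O)CCCC1=O | intermediate
4 | 2,2-dimethyl-2,6,7,8-tetrahydro-5H-chromen-5-one | CC1(C)C=CC2=C(CCCC2=O)O1 | intermediate
5 | 2,2-dimethyl-2,3,4,6,7,8-hexahydro-5H-chromen-5-one | CC1(C)CCC2=C(CCCC2=O)O1 | intermediate
6 | methyl bromoacetate | COC(=O)CBr | starting material
7 | lithium dienolate of 5 (deprotonated at C6) | [Li+].[O-]C1=CCCC2=C1CCC(C)(C)O2 | intermediate
8 | methyl 2-(2,2-dimethyl-5-oxo-3,4,5,6,7,8-hexahydro-2H-chromen-6-yl)acetate (racemic) | COC(=O)CC1CCC2=C(CCC(C)(C)O2)C1=O | intermediate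
9 | methanol | CO | starting material
10 | methyl 2-(5-methoxy-2,2-dimethylchroman-6-yl)acetate | COC(=O)Cc1ccc2OC(C)(C)CCc2c1OC | intermediate
11 | 2-(5-methoxy-2,2-dimethylchroman-6-yl)acetic acid | OC(=O)Cc1ccc2OC(C)(C)CCc2c1OC | intermediate
12 | resorcinol | Oc1cccc(O)c1 | starting material
13 | 1-(2,4-dihydroxyphenyl)-2-(5-methoxy-2,2-dimethylchroman-6-yl)ethan-1-one | COc1c(CC(=O)c2ccc(O)cc2O)ccc2OC(C)(C)CCc12 | intermediate
14 | benzyl bromide | BrCc1ccccc1 | starting material
15 | 1-[4-(benzyloxy)-2-hydroxyphenyl]-2-(5-methoxy-2,2-dimethylchroman-6-yl)ethan-1-one | COc1c(CC(=O)c2ccc(OCc3ccccc3)cc2O)ccc2OC(C)(C)CCc12 | intermediate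
16 | ethyl chlorooxoacetate | CCOC(=O)C(=O)Cl | starting material
17 | 5-(benzyloxy)-2-[2-(5-methoxy-2,2-dimethylchroman-6-yl)acetyl]phenyl ethyl oxalate | CCOC(=O)C(=O)Oc1cc(OCc2ccccc2)ccc1C(=O)Cc1ccc2OC(C)(C)CCc2c1OC | intermediate
18 | ethyl 7-(benzyloxy)-3-(5-methoxy-2,2-dimethylchroman-6-yl)-4-oxo-4H-chromene-2-carboxylate | CCOC(=O)c1oc2cc(OCc3ccccc3)ccc2c(=O)c1-c1ccc2OC(C)(C)CCc2c1OC | intermediate
19 | 7-(benzyloxy)-3-(5-methoxy-2,2-dimethylchroman-6-yl)-4-oxo-4H-chromene-2-carboxylic acid | OC(=O)c1oc2cc(OCc3ccccc3)ccc2c(=O)c1-c1ccc2OC(C)(C)CCc2c1OC | intermediate
20 | pentacyclic lactone (aryl ester between the chromone C2 carboxyl and the new oxygen on ring B C6') | COc1c2c(cc3OC(=O)c4oc5cc(OCc6ccccc6)ccc5c(=O)c4-c13)OC(C)(C)CC2 | intermediate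
21 | dipotassium 7-(benzyloxy)-3-(5-methoxy-2,2-dimethyl-7-oxidochroman-6-yl)-4-oxo-4H-chromene-2-carboxylate | [K+].[K+].[O-]C(=O)c1oc2cc(OCc3ccccc3)ccc2c(=O)c1-c1c([O-])cc2OC(C)(C)CCc2c1OC | intermediate
22 | benzyl 7-(benzyloxy)-3-[7-(benzyloxy)-5-methoxy-2,2-dimethylchroman-6-yl]-4-oxo-4H-chromene-2-carboxylate | O=C(OCc1ccccc1)c1oc2cc(OCc3ccccc3)ccc2c(=O)c1-c1c(OCc3ccccc3)cc2OC(C)(C)CCc2c1OC | intermediate
23 | 7-(benzyloxy)-3-[7-(benzyloxy)-5-methoxy-2,2-dimethylchroman-6-yl]-4-oxo-4H-chromene-2-carboxylic acid | OC(=O)c1oc2cc(OCc3ccccc3)ccc2c(=O)c1-c1c(OCc3ccccc3)cc2OC(C)(C)CCc2c1OC | intermediate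
24 | 7-(benzyloxy)-3-[7-(benzyloxy)-5-methoxy-2,2-dimethylchroman-6-yl]-4H-chromen-4-one | COc1c2CCC(C)(C)Oc2cc(OCc2ccccc2)c1-c1coc2cc(OCc3ccccc3)ccc2c1=O | intermediate
25 | glycyrrhizaisoflavone C | COc1c2c(cc(O)c1-c1coc3cc(O)ccc3c1=O)OC(C)(C)CC2 | target

## Step count and risks

Total step count: 13. Longest linear sequence: 13 steps (from cyclohexane-1,3-dione, 1).

**Step 10 (key step).** The reaction type is established for biaryl-2-carboxylic acids, but a 3-arylchromone-2-carboxylic acid has not been put through it.
- What may go wrong: cyclopalladation may be slow, because a carboxylate on the electron-poor pyrone carbon is a weak donor and the C3–C1' axis is twisted by three ortho substituents. Protodecarboxylation of the acid, or non-directed oxidation of the electron-rich ring B by the trivalent iodine reagent, could then take over.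
- Fallback: change the bond-forming manifold from organopalladium C–H cleavage to aroyloxy-radical cyclisation. Starting from 19, Cu(OAc)2 (catalytic) and dibenzoyl peroxide in hexafluoroisopropanol at 75 °C, a known lactonisation of biaryl-2-carboxylic acids, would return to the route at 20. In that manifold only addition at C6' can rearomatise by loss of hydrogen.

**Step 12.**
- What may go wrong: decarboxylation may stall because C2 is shielded by the ortho-disubstituted aryl group, and forcing the temperature invites loss of benzyl ethers.
- Fallback: excise ring C and rebuild it with one carbon. Starting from 23, KOH in aqueous ethanol at reflux adds at C2, opens ring C and cleaves the oxalyl unit by retro-Claisen reaction. This gives 1-[4-(benzyloxy)-2-hydroxyphenyl]-2-[7-(benzyloxy)-5-methoxy-2,2-dimethylchroman-6-yl]ethan-1-one F1. Heating F1 with Me2NCH(OMe)2 in toluene at 100 °C closes ring C through the enaminone and returns to the route at 24.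

**Step 4.**
- What may go wrong: acid-catalysed exchange of the ring D oxygen for methanol at the vinylogous ester stage would open ring D before aromatisation. Nuclear iodination of the electron-rich product is a second possibility.
- Fallback: separate dehydrogenation from methylation and avoid alcohol solvent. Starting from 8, CuBr2 and LiBr in acetonitrile at reflux (α'-bromination and loss of HBr) would give methyl 2-(5-hydroxy-2,2-dimethylchroman-6-yl)acetate F2. Methylation of F2 with MeI and K2CO3 in acetone returns to the route at 10.

**Step 11.**
- What may go wrong: hydroxide may add to chromone C2 and open ring C in competition with lactone cleavage. Incomplete benzylation of the phenoxide would lead to re-lactonisation on acidification.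
- Fallback: avoid hydroxide altogether. Starting from 20, alcoholysis with allyl alcohol and K2CO3 in DMF followed by benzyl bromide in the same flask would give allyl 7-(benzyloxy)-3-[7-(benzyloxy)-5-methoxy-2,2-dimethylchroman-6-yl]-4-oxo-4H-chromene-2-carboxylate F3. Deallylation of F3 with Pd(PPh3)4 (catalytic) and morpholine in THF, a neutral process through a π-allyl complex, returns to the route at 23.

**Step 13.**
- What may go wrong: over-reduction of the chromone C2–C3 double bond if hydrogenolysis of the hindered C6' benzyl ether is slow.
- Fallback: replace reduction by Lewis acid dealkylation. Starting from 24, BCl3 with pentamethylbenzene as cation scavenger in CH2Cl2 at −78 °C cleaves benzyl ethers in the presence of aryl methyl ethers. It cannot reduce the enone and arrives directly at 25.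

## Further compounds

F0 | step 10 | none | none
F1 | step 12 | 1-[4-(benzyloxy)-2-hydroxyphenyl]-2-[7-(benzyloxy)-5-methoxy-2,2-dimethylchroman-6-yl]ethan-1-one | COc1c(CC(=O)c2ccc(OCc3ccccc3)cc2O)c(OCc2ccccc2)cc2OC(C)(C)CCc12
F2 | step 4 | methyl 2-(5-hydroxy-2,2-dimethylchroman-6-yl)acetate | COC(=O)Cc1ccc2OC(C)(C)CCc2c1O
F3 | step 11 | allyl 7-(benzyloxy)-3-[7-(benzyloxy)-5-methoxy-2,2-dimethylchroman-6-yl]-4-oxo-4H-chromene-2-carboxylate | C=CCOC(=O)c1oc2cc(OCc3ccccc3)ccc2c(=O)c1-c1c(OCc3ccccc3)cc2OC(C)(C)CCc2c1OC
F0 | step 13 | none | none
A1 | alternative 1 | methyl 2-[4-methoxy-6-methyl-5-(3-methylbut-2-en-1-yl)-2-oxo-2H-pyran-3-yl]acetate | COC(=O)CC1=C(OC)C(CC=C(C)C)=C(C)OC1=O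
A2 | alternative 1 | methyl 2-[2,4-dihydroxy-6-methoxy-5-(3-methylbut-2-en-1-yl)phenyl]acetate | COC(=O)Cc1c(O)cc(O)c(CC=C(C)C)c1OC
A3 | alternative 2 | 3-(benzyloxy)-4-[7-(benzyloxy)-4-oxo-4H-chromen-3-yl]cyclobut-2-en-1-one | O=C1C=C(OCc2ccccc2)C1c1coc2cc(OCc3ccccc3)ccc2c1=O
A4 | alternative 2 | triisopropyl[(5-methylhex-5-en-1-yn-1-yl)oxy]silane | CC(=C)CCC#CO[Si](C(C)C)(C(C)C)C(C)C
A5 | alternative 2 | 7-(benzyloxy)-3-[6-(benzyloxy)-2-hydroxy-3-(3-methylbut-3-en-1-yl)-4-(triisopropylsilyloxy)phenyl]-4H-chromen-4-one | Oc1c(CCC(C)=C)c(O[Si](C(C)C)(C(C)C)C(C)C)cc(OCc2ccccc2)c1-c1coc2cc(OCc3ccccc3)ccc2c1=O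
A6 | alternative 3 | 7-(benzyloxy)-3-[2,6-bis(methoxymethoxy)-4-(2-methylbut-3-yn-2-yloxy)phenyl]-4H-chromen-4-one | C#CC(C)(C)Oc1cc(OCOC)c(-c2coc3cc(OCc4ccccc4)ccc3c2=O)c(OCOC)c1
A7 | alternative 3 | 7-(benzyloxy)-3-[5,7-bis(methoxymethoxy)-2,2-dimethyl-2H-chromen-6-yl]-4H-chromen-4-one | CC1(C)C=Cc2c(OCOC)c(-c3coc4cc(OCc5ccccc5)ccc4c3=O)c(OCOC)cc2O1
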